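The readings are calculated from invented constants.

In a one-step first-order world the fraction of a charge left falls by a constant factor per minute, so we reckon here with the fraction left and not with the fraction made. North and east are the same recipe, read at different times, and free monomer is fed for 6.0 min.

in all of them: free monomer 22 mM (fed, over 6.0 min)

| run | protic impurity | initiator | remark | time |
|---|---|---|---|---|
| Monday's | 1.1 mM | 0.59 mol% | run made earlier; the fed solution adds 0.20 times the starting volume |  |
| Sunday's | 1.1 mM | 0.92 mol% | run made earlier; the fed solution adds 0.20 times the starting volume |  |
| Saturday's | 0.55 mM | 0.42 mol% | run made earlier; the fed solution adds 0.20 times the starting volume |  |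
| north | 1.10 mM | 0.42 mol% | the fed solution adds 0.20 times the starting volume | 12 min |
| east | 1.10 mM | 0.42 mol% | the fed solution adds 0.20 times the starting volume | 6.0 min |

- Monday's (time / min: monomer in chains / %): 0.833: 1.3; 2.50: 8.0; 4.00: 18.0; 6.00: 33.3; 10.0: 57.5
- Sunday's (time / min: monomer in chains / %): 2.00: 7.9; 4.00: 20.1; 6.00: 37.9; 8.00: 53.9; 10.0: 65.3
- Saturday's (time / min: monomer in chains / %): 0.833: 0.4; 2.50: 6.8; 4.00: 15.6; 6.00: 30.2; 10.0: 51.9

(standard deviation of a reading: 0.5 percentage points)

- charges are per starting volume, the dose included; the dosed solution carries all of it
- the average divides the monomer in chains by the number of chains, living and dead together; two radicals that join make one chain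
- the numbers in the tables scatter with a standard deviation of 0.5 percentage points
- the earlier runs do not show the number of chains; that part of a forecast is a guess
- percentages count the whole charge, also what has not yet gone in

* which of the two ends with the longer chains by the average number of monomer units in a chain (living and dead chains, two that joined counted as one) ("neither" if they lie within 10%) (north / east / neither)
* average number of monomer units in a chain (living and dead chains, two that joined counted as one) at the end, north
* average number of monomer units in a chain (living and dead chains, two that joined counted as one) at the end, east

The first rung of our ladder is the feed. It brings 0.167 min⁻¹ of the charge, while Saturday's run, at north's loading of 0.42 mol%, reads 0.0730 min⁻¹ of the charge going into chains just before the feed ends; free monomer therefore piles up during Saturday's feed.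

The next rung comes after the feed. Saturday's readings give k_L = 0.0931 min⁻¹, the fraction-left constant: the fall per minute in the logarithm of the fraction of the charge not in chains once the feed has ended, a pseudo-first-order constant. Saturday's run has half of north's impurity, but Monday's slope, scaled by the square root of the loading, reads 0.0951 min⁻¹, close to k_L, so we carry k_L to north and east.

Its half-life, 7.45 min, is longer than the 6.00 min that separates east's end from north's. From Saturday's reading at the end of the feed we reckon 39.9% not in chains at 12 min, which makes monomer in chains twice its value at 6.0 min.

The count of chains is a rung we cannot place, since the earlier runs do not show it, so we give no length of our own. By our reckoning north ends the longer if its count of chains at 12 min is less than twice the count at 6.0 min; we lean towards north, but no reading supports that.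

The forecast says north, with 70 (20 to 350) for north and 60 (17 to 320) for east; in its words, “Chain number is a guess”.

The simulation gives north, with 197 for north and 151 for east, both longer than forecast.

    protic impurity + free monomer → quenched substrate (k = 0.660 L mol⁻¹ s⁻¹)
    2 growing radical → dead chain (k = 4.00 × 10⁸ L mol⁻¹ s⁻¹)
    initiator → 2 initiating radical (k = 0.00170 s⁻¹)
    free monomer + growing radical → monomer in chains + growing radical, rate k4*[growing radical]*[free monomer] (k = 1.40 × 10⁵ L mol⁻¹ s⁻¹)
    free monomer + initiating radical → growing radical + monomer in chains (k = 1.30 × 10⁶ L mol⁻¹ s⁻¹)

From north's 66.8% free monomer at 6.00 min, k_L reckons 38.2% at 12.0 min, and north holds 36.8%. For the neighbour, east read at 10 min, it reckons 46.1%, and that flask holds 43.9%. Neither north nor east has come to rest: at 120 min north holds 7.23% free monomer, more than the 0.00165% from k_L, with initiator at 0% and length 209, while east at 60.0 min reaches 207.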